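**Plan**

1. Retrosynthesis: (a) the phenolic O–H is masked as a benzyl carbonate; (b) the C11–C12 CH2–CH2 bond of the docosanoyl chain is cut into two primary alkyl radicals, each traced back to a carboxylic acid one carbon longer (dodecanoic acid and a dodecanedioic acid half-ester); (c) the ester C(=O)–O bond is cut to 3-(4-hydroxyphenyl)propan-1-ol and mono-tert-butyl dodecanedioate.
2. Enabling feature: C11 and C12 are the two central, unbranched CH2 carbons of the saturated C22 acyl chain. C11 lies nine CH2 groups from the ester carbonyl C1, C12 lies nine CH2 groups from the terminal CH3, and both are remote from the only ring (the 1,4-disubstituted benzene ring). The chain is therefore C12 + C12 − 2 CO2 by anodic decarboxylative radical coupling.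
3. Forward order: chemoselective esterification of the aliphatic OH (step 1), carbonate on the phenolic oxygen to make the benzene ring anodically inert (step 2), release of the ω-carboxylic acid (step 3), mixed Kolbe electrolysis with lauric acid to join the chain (step 4), hydrogenolysis of the carbonate (step 5). No ring is formed.
4. Remark on the chemistry: the target has no stereocentre and no stereogenic double bond, so it is a single achiral compound and no stereocontrol is needed.

Key step: step 4

**Route**

Step 1
Reactants: 1 3-(4-hydroxyphenyl)propan-1-ol; 2 12-(tert-butoxy)-12-oxododecanoic acid (mono-tert-butyl dodecanedioate)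
Product: 3 tert-butyl 3-(4-hydroxyphenyl)propyl dodecanedioate
Conditions: Novozym 435 (immobilised CAL-B), 4 Å MS, 2-methyl-2-butanol, 55 °C
Reagents that add atoms: none
Why: Lipase-catalysed esterification (serine-hydrolase acyl transfer) should acylate only the primary aliphatic hydroxyl, because the phenolic hydroxyl and the tertiary solvent alcohol are not accepted as acyl acceptors and the hindered tert-butyl ester is not accepted as acyl donor, while the sieves remove the water formed.

Step 2
Reactants: 3 tert-butyl 3-(4-hydroxyphenyl)propyl dodecanedioate
Product: 4 tert-butyl 3-(4-{[(benzyloxy)carbonyl]oxy}phenyl)propyl dodecanedioate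
Conditions: CbzCl (1.2 equiv), pyridine (1.5 equiv), CH2Cl2, 0 °C to rt
Reagents that add atoms: benzyl chloroformate, O=C(Cl)OCc1ccccc1
Why: O-Alkoxycarbonylation of the only free hydroxyl (the phenol) with a chloroformate should give the aryl benzyl carbonate, which lowers the electron density of the benzene ring for the anodic step and can later be removed by neutral hydrogenolysis.

Step 3
Reactants: 4 tert-butyl 3-(4-{[(benzyloxy)carbonyl]oxy}phenyl)propyl dodecanedioate
Product: 5 12-[3-(4-{[(benzyloxy)carbonyl]oxy}phenyl)propoxy]-12-oxododecanoic acid
Conditions: TFA/CH2Cl2 (1:3), 0 °C to rt, 1–2 h; co-evaporation with toluene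
Reagents that add atoms: none
Why: Acidolysis of the tert-butyl ester (alkyl–oxygen cleavage through the tert-butyl cation, lost as isobutene) should free the terminal carboxylic acid, while the primary alkyl ester and the benzyl carbonate, which cannot form a comparably stable cation, should survive the short exposure.

Step 4
Reactants: 5 12-[3-(4-{[(benzyloxy)carbonyl]oxy}phenyl)propoxy]-12-oxododecanoic acid (1 equiv); 6 dodecanoic acid (lauric acid, ca. 5 equiv)
Product: 7 3-(4-{[(benzyloxy)carbonyl]oxy}phenyl)propyl docosanoate
Conditions: undivided cell, smooth Pt anode, stainless-steel cathode, constant current ca. 0.2 A cm−2, KOH (ca. 5 mol% of total acid), MeOH, 40–45 °C, ca. 1.2–1.5 F per mol of total acid, stopped while the electrolyte is still weakly acidic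
Reagents that add atoms: none
Why: In this mixed (crossed) Kolbe electrolysis both carboxylates should be oxidised by one electron at the Pt anode and lose CO2, giving the undecyl radical from 6 and the primary 10-(alkoxycarbonyl)decyl radical from 5, which combine in the dense radical layer at the electrode to form the C11–C12 CH2–CH2 bond, while protons are reduced to H2 at the cathode. The closest known reaction type is the classical anodic chain extension of fatty acids, in which a fatty acid is cross-coupled with the half-ester of an α,ω-dicarboxylic acid. No ring is closed and no stereocentre is formed. The step needs cross-coupling in preference to homo-coupling, which is secured statistically by the roughly fivefold excess of cheap 6, so that nearly every ester-bearing radical should meet an undecyl radical; the homo-coupling by-products (docosane and a symmetrical docosanedioate diester) differ enough in polarity from 7 to be removed by chromatography. It also needs oxidation of carboxylate in preference to the arene, and radical coupling in preference to further oxidation to a cation (Hofer–Moest pathway); these are secured by the carboxylate layer on smooth Pt at high current density, by the electron-withdrawing carbonate on the phenolic oxygen, and by the fact that both radicals are unstabilised primary radicals at least nine CH2 groups away from the nearest carbonyl. The weakly acidic, only partly neutralised methanol should leave the alkyl ester and the carbonate intact.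

Step 5
Reactants: 7 3-(4-{[(benzyloxy)carbonyl]oxy}phenyl)propyl docosanoate
Product: 8 3-(4-hydroxyphenyl)propyl docosanoate
Conditions: H2 (1 atm), 10% Pd/C, EtOAc/THF, rt
Reagents that add atoms: none
Why: Hydrogenolysis of the benzylic C–O bond of the carbonate should give toluene and an aryl hydrogen carbonate that loses CO2 to the free phenol, while the non-benzylic 3-arylpropyl ester and the benzene ring are not reduced under these conditions.

**Compound list**

1 | 3-(4-hydroxyphenyl)propan-1-ol | OCCCc1ccc(O)cc1 | starting material
2 | 12-(tert-butoxy)-12-oxododecanoic acid | CC(C)(C)OC(=O)CCCCCCCCCCC(=O)O | starting material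
3 | tert-butyl 3-(4-hydroxyphenyl)propyl dodecanedioate | CC(C)(C)OC(=O)CCCCCCCCCCC(=O)OCCCc1ccc(O)cc1 | intermediate
4 | tert-butyl 3-(4-{[(benzyloxy)carbonyl]oxy}phenyl)propyl dodecanedioate | CC(C)(C)OC(=O)CCCCCCCCCCC(=O)OCCCc1ccc(OC(=O)OCc2ccccc2)cc1 | intermediate
5 | 12-[3-(4-{[(benzyloxy)carbonyl]oxy}phenyl)propoxy]-12-oxododecanoic acid | OC(=O)CCCCCCCCCCC(=O)OCCCc1ccc(OC(=O)OCc2ccccc2)cc1 | intermediate
6 | dodecanoic acid (lauric acid) | CCCCCCCCCCCC(=O)O | starting material
7 | 3-(4-{[(benzyloxy)carbonyl]oxy}phenyl)propyl docosanoate | CCCCCCCCCCCCCCCCCCCCCC(=O)OCCCc1ccc(OC(=O)OCc2ccccc2)cc1 | intermediate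
8 | 3-(4-hydroxyphenyl)propyl docosanoate | CCCCCCCCCCCCCCCCCCCCCC(=O)OCCCc1ccc(O)cc1 | target

**Summary**

Total step count: 5. Longest linear sequence: 5 steps (1 → 3 → 4 → 5 → 7 → 8).

Steps most likely to fail:

1. Step 4. The cross-coupling may be eroded by statistical homo-coupling of each acid. Competing anodic oxidation of the aryl ring, fouling of the anode by the waxy products, over-oxidation of the radicals to cations, or base-induced methanolysis of the carbonate near the cathode may also occur. The fallback forms the same C11–C12 bond by olefin metathesis without protecting groups. It sets out from 1: lipase-catalysed esterification (Novozym 435, as in step 1) with commercial dodec-11-enoic acid should give 3-(4-hydroxyphenyl)propyl dodec-11-enoate F1. Cross-metathesis of F1 with an excess of 1-dodecene (second-generation Ru benzylidene catalyst, CH2Cl2, 40 °C) should give 3-(4-hydroxyphenyl)propyl docos-11-enoate F2 as an E/Z mixture. Hydrogenation of the C11=C12 double bond (H2, Pd/C, EtOAc) should then give the target, so the fallback comes back to the route at 8.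

2. Step 1. The enzymatic acyl transfer may be slow or incomplete for this long-chain half-ester acid, or the selectivity for the aliphatic over the phenolic hydroxyl may be lost if a chemical acylation has to be substituted. The fallback reverses the order of the two O-functionalisations. It sets out from 1: phenoxide-selective carbonate formation under Schotten–Baumann conditions (CbzCl, aqueous NaOH, CH2Cl2, 0 °C) should give benzyl 4-(3-hydroxypropyl)phenyl carbonate F3. Carbodiimide esterification of its only free hydroxyl with 2 (EDC, cat. DMAP, CH2Cl2, 0 °C to rt) should give 4, where the fallback comes back to the route.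

3. Step 5. The heterogeneous hydrogenolysis may stall through low solubility of the waxy C22 ester or poisoning of the catalyst by traces carried over from the electrolysis. The fallback removes the carbonate by nucleophilic acyl substitution instead of reduction. It sets out from 7: pyrrolidine (1.5 equiv, THF, 0 °C to rt) should attack the activated aryl carbonate carbonyl and expel the phenoxide, while the unactivated alkyl ester does not undergo aminolysis at this temperature. This gives 8 directly and makes no new intermediate.

Further compounds
F1 | step 4 | 3-(4-hydroxyphenyl)propyl dodec-11-enoate | C=CCCCCCCCCCC(=O)OCCCc1ccc(O)cc1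
F2 | step 4 | 3-(4-hydroxyphenyl)propyl docos-11-enoate (E/Z mixture) | CCCCCCCCCCC=CCCCCCCCCCC(=O)OCCCc1ccc(O)cc1
F3 | step 1 | benzyl 4-(3-hydroxypropyl)phenyl carbonate | OCCCc1ccc(OC(=O)OCc2ccccc2)cc1
F0 | step 5 | none | none
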